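(The runs stem from a simulated flask with made-up constants; noise was put on by code.)

The midnight charge held 0.240 M of coupling partner against 0.200 M of substrate, 0.0400 M to spare on paper, yet that run stood at 0.1094 M target at 27 h with its slope fading. The summer run repeats this charge, so I needed to know where the curve stops and what target does afterwards.

| setting | midnight | dusk | winter | noon | summer |
|---|---|---|---|---|---|
| substrate | 0.200 M | 0.120 M | 0.200 M | 0.100 M | 0.200 M |
| coupling partner | 0.240 M | 0.160 M | 0.720 M | 0.240 M | 0.240 M |
| catalyst | 0.00200 M | 0.00200 M | 0.00200 M | 0.00200 M | 0.00200 M |
| time |  |  |  |  | 110 h |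

- midnight run (time / h: [target] / M): 1.1: 0.0158; 1.7: 0.0239; 2.7: 0.0331; 4.3: 0.0488; 6.8: 0.0654; 11: 0.0835; 17: 0.0982; 27: 0.1094
- dusk run (time / h: [target] / M): 1.1: 0.0066; 1.7: 0.0103; 2.7: 0.0144; 4.3: 0.0223; 6.8: 0.0297; 11: 0.0390; 17: 0.0492; 27: 0.0555
- winter run (time / h: [target] / M): 1.1: 0.0432; 1.7: 0.0624; 2.7: 0.0855; 4.3: 0.1143; 6.8: 0.1407; 11: 0.1628; 17: 0.1742; 27: 0.1760
- noon run (time / h: [target] / M): 1.1: 0.0080; 1.7: 0.0121; 2.7: 0.0180; 4.3: 0.0243; 6.8: 0.0341; 11: 0.0457; 17: 0.0551; 27: 0.0636

(scatter of a reading: 6 × 10⁻⁴ M)

- order of the initial rate in [coupling partner], near the charge of the midnight run, the rate being that where two percent of its substrate are target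
- order of the initial rate in [substrate], near the charge of the midnight run, the rate being that where two percent of its substrate are target (one fixed amount of target, the same in the runs compared)
- target in the summer run at 110 h, as a share of the substrate charged

- Overall: substrate + coupling partner -> target, with catalyst as catalyst.
- Constant volume, constant temperature.
- "The second partner" is coupling partner.
- An order is taken over about fifteen percent of the charge, up and down.

I began with the first readings. From midnight to noon they gave a substrate order of 0.982, and from midnight to winter a partner order of 0.916, from a chord already bent, so I committed to 1 for each. The midnight chord, taken at mean concentrations, gave a coupling constant of 0.322 M⁻¹ h⁻¹.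

Next I assumed that partner also leaks away by a first-order step, and divided its total loss rate by the substrate loss rate, so that time dropped out: each M of substrate turned costs 1 + a/c(substrate) of partner. Between 2.7 h and 6.8 h in the midnight run, with 0.0493 M target at the midpoint, the slope implied c(coupling partner) = 0.162 M. Integrating the ratio gave a = 0.101 M, the leak level: the c(substrate) at which partner is lost aside as fast as it couples.

For the summer run I tried 0.133 M of substrate turned. That overspent the partner by 0.004214 M, and one correction gave 0.132 M. Partner, though in excess on paper, is then the limiting reagent of the summer run by this reckoning, with 0.0683 M of substrate unturned.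

The weak link was my assumption that target stays. Winter, averaged over its last two readings, held 0.175 M target. Guessing 0.0125 M substrate left, the rule gave 0.252 M partner. Had target stayed, the 0.0249 M of unconverted substrate would have made 0.002023 M h⁻¹, more than the 1.800 × 10⁻⁴ M h⁻¹ seen. Balancing the two, with the winter target dated from 4.3 h, gave a target loss constant of 0.00432 h⁻¹. Dating the summer target at 6.8 h, where midnight reached about half of that turned amount, I committed to 42.2%.

The forecast, “suggesting reversibility”, gave orders of 0.93 in partner and 0.98 in substrate, and a share of 60.5%, higher than my share.

The summer run gave 44.5% at 110 h, and the orders near the midnight charge came to 1.0 in partner and 1.0 in substrate. A power law fitted over the runs forecast 86.2% for this flask.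

    catalyst + substrate + coupling partner → target + catalyst (162.7 M⁻² h⁻¹)
    coupling partner → lost reagent (0.02938 h⁻¹)
    target → decomposed product (0.004392 h⁻¹)

At the leak level of 0.101 M, the rule sent 0.108 M of the summer partner aside. In the winter run, midway between a quarter and half of the substrate made, the same rule gave 0.0241 M h⁻¹, and the times of those two marks give 0.0235 M h⁻¹.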